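## Structural features

The target, C24H14O11, is an achiral, fully aromatic heptaphenol made of four benzene rings that are joined only by oxygen bridges and one biaryl bond. Ring A is a 3,5-dihydroxyphenyl group bound through an ether oxygen to B1 of ring B; ring B has OH at B2 and B4, H at B3, and is fused to ring D through a 1,4-dioxin in which the oxygen on B5 is bonded to D6 and the oxygen on B6 to D1. Ring D (OH at D2, H at D3) and ring F form a dibenzofuran: the furan oxygen links D4 and F1, the biaryl bond links D5 and F6, and ring F has OH at F3 and F5 and H at F2 and F4. There is no stereocentre, so every problem is regiochemical: ring D is pentasubstituted with four oxygens, both bay carbons (F5 and D6) carry oxygen, and the dioxin is unsymmetrical (the D6 oxygen must end next to B4, the D1 oxygen next to B1). The free polyphenol, with phloroglucinol- and pyrogallol-type rings, is easily oxidised, above all in base, so all hydroxyls are carried as ethers and released last; the C–O–C bridges themselves are robust. The real difficulty is to place eleven oxygens with the right differentiation and to close the dioxin in one sense only, because a phenoxide ortho to a diaryl ether on an activated ring can change places by Smiles rearrangement. The key step uses the fact that the F1–F6 bond is the C2–C3 bond of a benzofuran and that F3 and F5 are 1,3-related oxygens separated by CH. That is the pattern a benzofuran-2-yl ketene (carbonyl carbon becoming F5) and an alkoxyacetylene (oxygen-bearing carbon becoming F3) assemble.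

## Logic of the disconnections

32 from 31: the seven O–alkyl bonds are cut last. The phenols stay masked through all basic and oxidative steps; the forward step needs one reagent that cleaves methyl and ethyl aryl ethers but not diaryl ethers.

31 from 29 (through 30): the D1–O–B6 bond of the dioxin is cut. It is made only after ring B has lost its activating formyl groups, so the freed D1 phenoxide cannot add to B5 and exchange with the D6 oxygen. The demand is a metal-catalysed C–O coupling at a crowded aryl bromide, helped by the six-membered ring that forms.

29 from 26 (through 28): the B2–O and B4–O bonds are traced back to formyl carbons. The formyl groups first activate ring B for substitution and are then turned into oxygen; the forward oxidation needs aryl migration on a ring carrying two aryloxy groups.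

26 from 19, 23 and 24: the B5–O and B1–O bonds are cut. This splits the molecule into the dibenzofuran, a three-carbon-pattern hub and ring A; the two fluorines of 23 are equivalent and doubly activated, the bromine-bearing carbon is not. The forward step needs stepwise mono-substitution and a D1 oxygen that stays masked.

23 from 20 (through 21): one formyl C–C bond is cut; the forward step needs lithiation ortho to fluorine without loss of LiF or bromine migration.

19 from 15 (through 16 and 17): the D6–O bond is traced to a D6 formyl group and then to D6–H. The free D1 hydroxyl of 15 is the only handle that can direct a one-carbon electrophile to the bay carbon D6 and away from the more electron-rich ring F; masking D1 before the oxidation leaves the two dioxin oxygens differentiated.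

15 from 13 (through 14): protecting-group changes only. The new bay phenol is capped so that it cannot direct the formylation, and the benzyl ether is the one group that can be removed without touching methyl and ethyl ethers.

13 from 8 and 9: ring F is cut at F2–F3, F4–F5 and F5–F6 (and F1–F2, which the Wolff shift makes). This removes a whole ring with its 1,3-dioxygen pattern and leaves a benzofuran whose furan is already in place; the forward step needs a regioselective ketene–alkyne union and closure at the single free furan carbon.

8 from 6, and 6 from 4 and 5: the C–N2 bond, then the furan O–C2 and C2–C3 bonds are cut, down to a salicylaldehyde and a three-carbon chloro ketone.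

4 from 3, and 3 from 1: the formyl C–C bond ortho to the phenol, then the phenol C–O bond (from the aldehyde of 1) are cut, reaching a commercial vanillin ether that already has D1 and D2 differentiated.

## Other disconnections considered

Alternative 1: The cut is the D5–F6 biaryl bond, made last inside a macrocycle. The precursor would be the 12-membered diaryl ether A2, with D4–O–F1 already in place and the two bay oxygens tied by a tetraisopropyldisiloxane bridge. An oxidative dehydrogenative coupling of the C–H bonds at D5 and F6 would close the furan and give dibenzofuran A1.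
- In its favour: both bay oxygens are present from the start. On this point the alternative is better than the chosen plan, which must add the D6 oxygen after the annulation at a hindered carbon. The tether also forces coupling at the two carbons that lie between two oxygens, which an untethered diaryl ether would avoid. Both arenes are cheap oxygenated benzenes, so in material cost it is at least the equal.
- Against it here: the coupling is a radical-cation or double C–H palladation process on two very electron-rich rings, with no built-in regiochemistry beyond the tether. Over-oxidation to quinones and intermolecular coupling compete, and aryl O–Si bonds are labile to the acids such oxidants usually need. A2 needs a diaryl ether synthesis between hindered partners plus a medium-ring silylation under dilution, and A1 carries a strained nine-membered bridge.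
- Comparison: removing the bridge would free both bay phenols at once, so the D6/F5 differentiation needed for the dioxin would still have to be solved. The step count to a differentiated dibenzofuran is expected to be comparable; in mechanistic predictability the chosen pericyclic cascade is ahead.

Alternative 2: The cut is all three aryl–oxygen bonds on ring B (B5–O, B6–O, B1–O) at once. In one pot the D6 phenoxide of a dibenzofuran such as A5, then its fluoride-unmasked D1 phenoxide, then the phenoxide of 24 would displace the three fluorines of 4,5,6-trifluoroisophthalaldehyde A4. The product is dialdehyde A3, whose formyl groups become the B2 and B4 hydroxyls by Dakin oxidation.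
- In its favour: three C–O bonds and one ring in one flask, no transition metal, and an endgame two to three steps shorter than the chosen one. On step economy and convergence the alternative is the better.
- It is not a rival for the dibenzofuran, since it needs a partner like A5 that the chosen key step supplies. The chosen route in fact uses a close relative of A4 (compound 23) for the first two of the three bonds.
- Against it: the ring-closing displacement must occur at the only fluorine that is meta to both formyl groups, while the neighbouring diaryl ether carbon B5 is ortho and para to them. A free D1 phenoxide is therefore expected to add to B5 more readily than to B6, giving a spiro Meisenheimer adduct that can reopen either way (Smiles rearrangement). The D1 and D6 oxygens may then exchange before closure, and the protecting-group differentiation no longer guarantees which dioxin isomer forms.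
- Comparison: the chosen plan pays the extra steps (Dakin oxidation and methylation before a copper-catalysed closure at bromide) so that the dioxin regiochemistry is fixed by construction and not by relative rates.

Alternative 3: The cut is ring D itself, at D3–D4, traced back to cyclobutenone A7 (racemic at a carbinol carbon that is lost on aromatisation). Heating A7 would open the four-membered ring to a dienylketene whose ketene carbon (D4) closes onto the terminus of the methoxyvinyl group (D3), giving hydroquinone A6 with the future ring F on D5 and oxygens on D1, D2, D4 and D6.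
- In its favour: all four oxygens of ring D arrive in one thermal step, with the D6 oxygen in place and distinguishable. Here the alternative is better than the chosen plan.
- Mechanistically it belongs to the same family as the chosen key step (four-electron opening of a cyclobutenone to a ketene, then six-electron closure), so in predictability of the ring-forming event the two are equal; it needs no photochemistry.
- Against it here: the work moves into making A7, which needs two successive regiocontrolled additions to a squarate ester, the first by a 2,6-disubstituted aryl nucleophile. A6 is an electron-rich hydroquinone, easily oxidised to the quinone, with two free hydroxyls to tell apart. The furan would then have to be closed by phenoxide displacement of fluoride on an unactivated dimethoxyaryl ring, which normally requires forcing conditions.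
- Comparison: ring F would be bought and not built, so its F3/F5 pattern is as secure as in the chosen plan. The step count to a dibenzofuran at the level of 19 is expected to be similar; the chosen plan has the easier furan, the alternative the easier D6 oxygen.

Key step: step 5

Remark on the chemistry: 3-bromo-2,4-difluorobenzaldehyde (20) is taken as a catalogue compound.
Remark on the chemistry: the annulation makes four ring bonds (F1–F2 in the Wolff shift, then F2–F3, F4–F5, F5–F6), because the aryl–acyl bond of the diazo ketone is broken and re-formed one carbon further on; no structural error was found in precursor 8 or product 13, and the benzyl ether on D1 is kept.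
Remark on the chemistry: the dioxin is closed by copper catalysis on a deactivated ring B, not by fluoride displacement on the activated dialdehyde, to exclude Smiles exchange of the D1 and D6 oxygens.

## Route

Step 1
Reactants: 1 4-(benzyloxy)-3-methoxybenzaldehyde (O-benzylvanillin)
Product: 3 4-(benzyloxy)-3-methoxyphenol, via aryl formate 2 (not isolated)
Conditions: mCPBA, CH2Cl2, 0 °C → rt; then K2CO3, MeOH, rt
Reagents that add atoms: mCPBA (3-chloroperoxybenzoic acid), O=C(OO)c1cccc(Cl)c1
Why: Dakin oxidation in its Baeyer–Villiger form; the para-benzyloxy group makes the aryl group migrate to give formate 2, and mild methanolysis frees the phenol whose oxygen becomes the furan oxygen on D4.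

Step 2
Reactants: 3 4-(benzyloxy)-3-methoxyphenol
Product: 4 5-(benzyloxy)-2-hydroxy-4-methoxybenzaldehyde
Conditions: MgCl2, Et3N, (CH2O)n, MeCN, reflux
Reagents that add atoms: paraformaldehyde (as formaldehyde), C=O
Why: Casnati–Skattebøl ortho-formylation; the magnesium phenoxide delivers formaldehyde only to an ortho carbon and a second formaldehyde accepts hydride. The ortho site between OH and OMe is shielded, so the formyl group enters para to the methoxy group (D5).

Step 3
Reactants: 4 5-(benzyloxy)-2-hydroxy-4-methoxybenzaldehyde; 5 chloroacetone
Product: 6 1-[5-(benzyloxy)-6-methoxy-1-benzofuran-2-yl]ethan-1-one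
Conditions: K2CO3, DMF, 80 °C
Reagents that add atoms: none
Why: Rap–Stoermer condensation; phenoxide O-alkylation by the α-chloro ketone, then intramolecular aldol condensation onto the ortho-formyl group and dehydration give the 2-acetylbenzofuran.

Step 4
Reactants: 6 1-[5-(benzyloxy)-6-methoxy-1-benzofuran-2-yl]ethan-1-one
Product: 8 1-[5-(benzyloxy)-6-methoxy-1-benzofuran-2-yl]-2-diazoethan-1-one, via trifluoroacetyl diketone 7 (not isolated)
Conditions: LiN(SiMe3)2, THF, −78 °C; CF3CO2CH2CF3; then 4-acetamidobenzenesulfonyl azide, Et3N, H2O (1 equiv), MeCN, rt
Reagents that add atoms: 4-acetamidobenzenesulfonyl azide, CC(=O)Nc1ccc(S(=O)(=O)N=[N+]=[N-])cc1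
Why: Detrifluoroacetylative diazo transfer; the lithium enolate of the methyl ketone is acylated by 2,2,2-trifluoroethyl trifluoroacetate (O=C(OCC(F)(F)F)C(F)(F)F) to give 7, and the sulfonyl azide then transfers N2 while the trifluoroacetyl group leaves on the sulfonamide nitrogen. A simple methyl ketone does not undergo direct diazo transfer, and this sulfonyl azide is a less hazardous choice than mesyl azide or a diazomethane acylation.

Step 5
Reactants: 8 1-[5-(benzyloxy)-6-methoxy-1-benzofuran-2-yl]-2-diazoethan-1-one; 9 ethoxyacetylene
Product: 13 8-(benzyloxy)-3-ethoxy-7-methoxydibenzofuran-1-ol, via benzofuranylketene 10 (not isolated), via ethoxycyclobutenone 11 (not isolated), via dienylketene 12 (not isolated)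
Conditions: 9 (3 equiv), ClCH2CH2Cl (degassed), hν (medium-pressure Hg lamp, Vycor filter), 20 °C; then 80 °C
Reagents that add atoms: none
Why: This is a Danheiser-type photochemical benzannulation of a heteroaryl α-diazo ketone with an alkoxyalkyne, the closest known reaction type. Light expels N2 and the benzofuran-2-yl group shifts from the acyl carbon to the diazo carbon (Wolff rearrangement), which makes F1–F2 and ketene 10. The unsubstituted, nucleophilic carbon of 9 adds to the electrophilic ketene carbonyl carbon (F4–F5) and the zwitterion collapses (F2–F3) to the 3-ethoxy-4-arylcyclobutenone 11; this polarity match is the regiochemical control that puts OEt on F3 and the future hydroxyl on F5, with CH at F2 and F4. Four-electron electrocyclic opening of 11, under the irradiation or on warming, breaks the original acyl–diazo carbon bond and gives dienylketene 12. Ring F is then closed by a thermal six-electron electrocyclisation in which the ketene carbon bonds to furan carbon F6, the only free position and one whose C2=C3 bond has enol-ether character and little aromaticity to lose, and the cyclohexadienone tautomerises to the phenol. No stereocentre survives, since the sp3 carbons of 11 and of the dienone are flattened on aromatisation. The selectivity needed is capture of 10 by the alkyne in preference to dimerisation or acylation of the product phenol, which excess 9 and dilution secure, and the heating period completes the opening of residual 11.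

Step 6
Reactants: 13 8-(benzyloxy)-3-ethoxy-7-methoxydibenzofuran-1-ol
Product: 14 8-(benzyloxy)-3-ethoxy-1,7-dimethoxydibenzofuran
Conditions: MeI, K2CO3, acetone, reflux
Reagents that add atoms: iodomethane, CI
Why: Williamson methylation caps the new bay phenol (F5), which would otherwise direct the later magnesium-mediated formylation onto ring F.

Step 7
Reactants: 14 8-(benzyloxy)-3-ethoxy-1,7-dimethoxydibenzofuran
Product: 15 7-ethoxy-3,9-dimethoxydibenzofuran-2-ol
Conditions: H2 (1 atm), Pd/C, EtOAc–MeOH, rt
Reagents that add atoms: none
Why: Hydrogenolysis of the benzyl ether frees the D1 hydroxyl; aryl methyl and ethyl ethers and the dibenzofuran are inert.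

Step 8
Reactants: 15 7-ethoxy-3,9-dimethoxydibenzofuran-2-ol
Product: 16 7-ethoxy-2-hydroxy-3,9-dimethoxydibenzofuran-1-carbaldehyde
Conditions: MgCl2, Et3N, (CH2O)n, THF, reflux
Reagents that add atoms: paraformaldehyde (as formaldehyde), C=O
Why: Casnati–Skattebøl ortho-formylation; delivery from the D1 magnesium phenoxide can reach only D6 because D2 carries OMe. The carbon that will bear the second dioxin oxygen is thus functionalised without a free electrophile meeting the more electron-rich ring F.

Step 9
Reactants: 16 7-ethoxy-2-hydroxy-3,9-dimethoxydibenzofuran-1-carbaldehyde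
Product: 17 7-ethoxy-3,9-dimethoxy-2-[2-(trimethylsilyl)ethoxy]dibenzofuran-1-carbaldehyde
Conditions: Me3SiCH2CH2OH, PPh3, DIAD, THF, 0 °C → rt
Reagents that add atoms: 2-(trimethylsilyl)ethanol, C[Si](C)(C)CCO
Why: Mitsunobu etherification of the acidic salicylaldehyde-type phenol; unlike a silyl ether, the 2-(trimethylsilyl)ethyl ether cannot migrate to a neighbouring oxygen, it survives peracid, carbonate and methylation, and fluoride removes it later.

Step 10
Reactants: 17 7-ethoxy-3,9-dimethoxy-2-[2-(trimethylsilyl)ethoxy]dibenzofuran-1-carbaldehyde
Product: 19 7-ethoxy-3,9-dimethoxy-2-[2-(trimethylsilyl)ethoxy]dibenzofuran-1-ol, via aryl formate 18 (not isolated)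
Conditions: mCPBA, NaHCO3, CH2Cl2, 0 °C → rt; then K2CO3, MeOH, rt
Reagents that add atoms: mCPBA (3-chloroperoxybenzoic acid), O=C(OO)c1cccc(Cl)c1
Why: Dakin oxidation in its Baeyer–Villiger form; the ortho-alkoxy group and the electron-rich ring favour aryl migration, and methanolysis of 18 gives the free D6 phenol while D1 stays masked, so the two dioxin oxygens are differentiated.

Step 11
Reactants: 20 3-bromo-2,4-difluorobenzaldehyde
Product: 21 2-(3-bromo-2,4-difluorophenyl)-1,3-dioxolane
Conditions: HOCH2CH2OH, TsOH·H2O (cat.), toluene, reflux (Dean–Stark)
Reagents that add atoms: ethane-1,2-diol, OCCO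
Why: Acid-catalysed acetalisation protects the aldehyde from the amide base of the next step.

Step 12
Reactants: 21 2-(3-bromo-2,4-difluorophenyl)-1,3-dioxolane
Product: 23 5-bromo-4,6-difluorobenzene-1,3-dicarbaldehyde, via acetal aldehyde 22 (not isolated)
Conditions: LiN(iPr)2, THF, −78 °C; DMF, −78 °C; then 2 M HCl, THF, rt
Reagents that add atoms: N,N-dimethylformamide, CN(C)C=O
Why: Directed ortho-lithiation; the only proton ortho to fluorine is the most acidic, and the aryllithium is held at −78 °C to avoid loss of LiF and bromine migration. DMF formylates it and aqueous acid releases both aldehydes.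

Step 13
Reactants: 19 7-ethoxy-3,9-dimethoxy-2-[2-(trimethylsilyl)ethoxy]dibenzofuran-1-ol; 23 5-bromo-4,6-difluorobenzene-1,3-dicarbaldehyde; 24 3,5-dimethoxyphenol
Product: 26 5-bromo-4-(3,5-dimethoxyphenoxy)-6-({7-ethoxy-3,9-dimethoxy-2-[2-(trimethylsilyl)ethoxy]dibenzofuran-1-yl}oxy)benzene-1,3-dicarbaldehyde, via monoaryl ether 25 (not isolated)
Conditions: 19, 23 (1.1 equiv), K2CO3, DMF, 0 °C → rt; then 24, K2CO3, 40 °C
Reagents that add atoms: none
Why: Two successive SNAr displacements; each fluorine of 23 is ortho to one formyl group and para to the other, while the bromine-bearing carbon is meta to both and is left alone. The first aryloxy group donates into both formyl-bearing carbons and slows the second displacement, which allows the stepwise order, and the masked D1 oxygen means no ortho-phenoxide can attack the activated ring.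

Step 14
Reactants: 26 5-bromo-4-(3,5-dimethoxyphenoxy)-6-({7-ethoxy-3,9-dimethoxy-2-[2-(trimethylsilyl)ethoxy]dibenzofuran-1-yl}oxy)benzene-1,3-dicarbaldehyde
Product: 28 5-bromo-4-(3,5-dimethoxyphenoxy)-6-({7-ethoxy-3,9-dimethoxy-2-[2-(trimethylsilyl)ethoxy]dibenzofuran-1-yl}oxy)benzene-1,3-diol, via bis-formate 27 (not isolated)
Conditions: mCPBA, NaHCO3, CH2Cl2, 0 °C → rt; then K2CO3, MeOH, rt
Reagents that add atoms: mCPBA (3-chloroperoxybenzoic acid), O=C(OO)c1cccc(Cl)c1
Why: Double Dakin oxidation in its Baeyer–Villiger form; each formyl group has an ortho and a para aryloxy group to support aryl migration. The two activating groups become the B2 and B4 hydroxyls and ring B becomes electron-rich.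

Step 15
Reactants: 28 5-bromo-4-(3,5-dimethoxyphenoxy)-6-({7-ethoxy-3,9-dimethoxy-2-[2-(trimethylsilyl)ethoxy]dibenzofuran-1-yl}oxy)benzene-1,3-diol
Product: 29 1-[2-bromo-3-(3,5-dimethoxyphenoxy)-4,6-dimethoxyphenoxy]-7-ethoxy-3,9-dimethoxy-2-[2-(trimethylsilyl)ethoxy]dibenzofuran
Conditions: MeI, K2CO3, DMF, rt
Reagents that add atoms: iodomethane, CI
Why: Williamson methylation of both ring B phenols, so that the D1 phenoxide is the only nucleophile in the ring closure.

Step 16
Reactants: 29 1-[2-bromo-3-(3,5-dimethoxyphenoxy)-4,6-dimethoxyphenoxy]-7-ethoxy-3,9-dimethoxy-2-[2-(trimethylsilyl)ethoxy]dibenzofuran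
Product: 31 hepta-O-alkyl ether of the target (OEt on F3; OMe on F5, D2, B2, B4 and both ring A oxygens), via bromo phenol 30 (not isolated)
Conditions: CsF, DMF, 90 °C; then CuI, picolinic acid, K3PO4, 110 °C
Reagents that add atoms: none
Why: Fluoride attacks silicon and the β-silylethyl ether fragments to ethene, Me3SiF and the D1 phenoxide; an intramolecular Ullmann etherification under monovalent copper catalysis then closes the six-membered dioxin at the bromine-bearing B6. Ring B is no longer activated, so a spiro Meisenheimer adduct at B5 (Smiles rearrangement) cannot exchange the D1 and D6 oxygens, and the regiochemistry set in step 13 is kept.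

Step 17
Reactants: 31 hepta-O-alkyl ether of the target
Product: 32 target CNP0256302.0
Conditions: BBr3, CH2Cl2, −78 °C → rt; then MeOH, H2O (argon)
Reagents that add atoms: none
Why: Lewis acid dealkylation of six methyl ethers and one ethyl ether; diaryl ether, dioxin and furan C–O bonds resist BBr3, and the air-sensitive polyphenol is worked up and purified under inert gas.

## Compound list

1 | 4-(benzyloxy)-3-methoxybenzaldehyde (O-benzylvanillin) | COc1cc(C=O)ccc1OCc1ccccc1 | starting material
2 | 4-(benzyloxy)-3-methoxyphenyl formate | COc1cc(OC=O)ccc1OCc1ccccc1 | intermediate (not isolated)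
3 | 4-(benzyloxy)-3-methoxyphenol | COc1cc(O)ccc1OCc1ccccc1 | intermediate
4 | 5-(benzyloxy)-2-hydroxy-4-methoxybenzaldehyde | COc1cc(O)c(C=O)cc1OCc1ccccc1 | intermediate
5 | chloroacetone | CC(=O)CCl | starting material
6 | 1-[5-(benzyloxy)-6-methoxy-1-benzofuran-2-yl]ethan-1-one | COc1cc2oc(C(C)=O)cc2cc1OCc1ccccc1 | intermediate
7 | 1-[5-(benzyloxy)-6-methoxy-1-benzofuran-2-yl]-4,4,4-trifluorobutane-1,3-dione | COc1cc2oc(C(=O)CC(=O)C(F)(F)F)cc2cc1OCc1ccccc1 | intermediate (not isolated)
8 | 1-[5-(benzyloxy)-6-methoxy-1-benzofuran-2-yl]-2-diazoethan-1-one | COc1cc2oc(C(=O)C=[N+]=[N-])cc2cc1OCc1ccccc1 | intermediate (key-step precursor)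
9 | ethoxyacetylene | CCOC#C | starting material
10 | [5-(benzyloxy)-6-methoxy-1-benzofuran-2-yl]ketene | COc1cc2oc(C=C=O)cc2cc1OCc1ccccc1 | intermediate (not isolated)
11 | 4-[5-(benzyloxy)-6-methoxy-1-benzofuran-2-yl]-3-ethoxycyclobut-2-en-1-one (racemic, transient) | CCOC1=CC(=O)C1c1cc2cc(OCc3ccccc3)c(OC)cc2o1 | intermediate (not isolated)
12 | (3E)-4-[5-(benzyloxy)-6-methoxy-1-benzofuran-2-yl]-3-ethoxybuta-1,3-dien-1-one | O=C=C/C(OCC)=C\c1cc2cc(OCc3ccccc3)c(OC)cc2o1 | intermediate (not isolated)
13 | 8-(benzyloxy)-3-ethoxy-7-methoxydibenzofuran-1-ol | COc1cc2oc3cc(OCC)cc(O)c3c2cc1OCc1ccccc1 | intermediate (key-step product)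
14 | 8-(benzyloxy)-3-ethoxy-1,7-dimethoxydibenzofuran | COc1cc2oc3cc(OCC)cc(OC)c3c2cc1OCc1ccccc1 | intermediate
15 | 7-ethoxy-3,9-dimethoxydibenzofuran-2-ol | COc1cc2oc3cc(OCC)cc(OC)c3c2cc1O | intermediate
16 | 7-ethoxy-2-hydroxy-3,9-dimethoxydibenzofuran-1-carbaldehyde | COc1cc2oc3cc(OCC)cc(OC)c3c2c(C=O)c1O | intermediate
17 | 7-ethoxy-3,9-dimethoxy-2-[2-(trimethylsilyl)ethoxy]dibenzofuran-1-carbaldehyde | COc1cc2oc3cc(OCC)cc(OC)c3c2c(C=O)c1OCC[Si](C)(C)C | intermediate
18 | 7-ethoxy-3,9-dimethoxy-2-[2-(trimethylsilyl)ethoxy]dibenzofuran-1-yl formate | COc1cc2oc3cc(OCC)cc(OC)c3c2c(OC=O)c1OCC[Si](C)(C)C | intermediate (not isolated)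
19 | 7-ethoxy-3,9-dimethoxy-2-[2-(trimethylsilyl)ethoxy]dibenzofuran-1-ol | COc1cc2oc3cc(OCC)cc(OC)c3c2c(O)c1OCC[Si](C)(C)C | intermediate
20 | 3-bromo-2,4-difluorobenzaldehyde | O=Cc1ccc(F)c(Br)c1F | starting material
21 | 2-(3-bromo-2,4-difluorophenyl)-1,3-dioxolane | Fc1ccc(C2OCCO2)c(F)c1Br | intermediate
22 | 3-bromo-5-(1,3-dioxolan-2-yl)-2,4-difluorobenzaldehyde | O=Cc1cc(C2OCCO2)c(F)c(Br)c1F | intermediate (not isolated)
23 | 5-bromo-4,6-difluorobenzene-1,3-dicarbaldehyde | O=Cc1cc(C=O)c(F)c(Br)c1F | intermediate
24 | 3,5-dimethoxyphenol | COc1cc(O)cc(OC)c1 | starting material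
25 | 5-bromo-4-fluoro-6-({7-ethoxy-3,9-dimethoxy-2-[2-(trimethylsilyl)ethoxy]dibenzofuran-1-yl}oxy)benzene-1,3-dicarbaldehyde | COc1cc2oc3cc(OCC)cc(OC)c3c2c(Oc2c(C=O)cc(C=O)c(F)c2Br)c1OCC[Si](C)(C)C | intermediate (not isolated)
26 | 5-bromo-4-(3,5-dimethoxyphenoxy)-6-({7-ethoxy-3,9-dimethoxy-2-[2-(trimethylsilyl)ethoxy]dibenzofuran-1-yl}oxy)benzene-1,3-dicarbaldehyde | COc1cc(OC)cc(Oc2c(C=O)cc(C=O)c(Oc3c(OCC[Si](C)(C)C)c(OC)cc4oc5cc(OCC)cc(OC)c5c34)c2Br)c1 | intermediate
27 | bis-formate of 28 (benzene-1,3-diyl diformate) | COc1cc(OC)cc(Oc2c(OC=O)cc(OC=O)c(Oc3c(OCC[Si](C)(C)C)c(OC)cc4oc5cc(OCC)cc(OC)c5c34)c2Br)c1 | intermediate (not isolated)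
28 | 5-bromo-4-(3,5-dimethoxyphenoxy)-6-({7-ethoxy-3,9-dimethoxy-2-[2-(trimethylsilyl)ethoxy]dibenzofuran-1-yl}oxy)benzene-1,3-diol | COc1cc(OC)cc(Oc2c(O)cc(O)c(Oc3c(OCC[Si](C)(C)C)c(OC)cc4oc5cc(OCC)cc(OC)c5c34)c2Br)c1 | intermediate
29 | 1-[2-bromo-3-(3,5-dimethoxyphenoxy)-4,6-dimethoxyphenoxy]-7-ethoxy-3,9-dimethoxy-2-[2-(trimethylsilyl)ethoxy]dibenzofuran | COc1cc(OC)cc(Oc2c(OC)cc(OC)c(Oc3c(OCC[Si](C)(C)C)c(OC)cc4oc5cc(OCC)cc(OC)c5c34)c2Br)c1 | intermediate
30 | 1-[2-bromo-3-(3,5-dimethoxyphenoxy)-4,6-dimethoxyphenoxy]-7-ethoxy-3,9-dimethoxydibenzofuran-2-ol (present as its caesium phenoxide) | COc1cc(OC)cc(Oc2c(OC)cc(OC)c(Oc3c(O)c(OC)cc4oc5cc(OCC)cc(OC)c5c34)c2Br)c1 | intermediate (not isolated)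
31 | hepta-O-alkyl ether of the target (3,5-dimethoxyphenoxy on B1; OMe on B2, B4, D2, F5; OEt on F3) | COc1cc(OC)cc(Oc2c(OC)cc(OC)c3c2Oc2c(OC)cc4oc5cc(OCC)cc(OC)c5c4c2O3)c1 | intermediate
32 | CNP0256302.0, the heptaphenol (3,5-dihydroxyphenoxy on B1; OH on B2, B4, D2, F3, F5) | Oc1cc(O)cc(Oc2c(O)cc(O)c3c2Oc2c(O)cc4oc5cc(O)cc(O)c5c4c2O3)c1 | target

## Step count and least certain steps

Total: 17 steps. Longest linear sequence: 15 steps (steps 1–10 and 13–17); steps 11–12 are a two-step branch that supplies 23.

Step 5 (key step). The ketene may be consumed by paths other than the (2+2) union, namely dimerisation or acylation of the newly formed phenol, or the cascade may stall at the cyclobutenone. The causes are a volatile, polymerisable alkyne under long irradiation and a product that absorbs in the same region and screens the diazo ketone. Fallback, setting out from 8 and returning at 13: a thermal, stepwise route to the same cyclobutenone. Wolff rearrangement of 8 with PhCO2Ag (cat.) and Et3N in aqueous dioxane (Arndt–Eistert conditions) should give [5-(benzyloxy)-6-methoxy-1-benzofuran-2-yl]acetic acid F1. Oxalyl chloride with catalytic DMF should convert it into [5-(benzyloxy)-6-methoxy-1-benzofuran-2-yl]acetyl chloride F2. Slow addition of Et3N to F2 and 9 in CH2Cl2 generates ketene 10 by dehydrochlorination and traps it as cyclobutenone 11, which is isolated and heated in toluene (80–110 °C) to give 13.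

Step 8. The formylation may stall because D6 lies in the bay opposite the F5 methoxy group and the magnesium-bound hydroxymethyl intermediate is crowded; prolonged heating with formaldehyde then invites condensation at ring F. Fallback, setting out from 15 and returning at 16: a sigmatropic route to the same carbon. Allyl bromide and K2CO3 should give 2-(allyloxy)-7-ethoxy-3,9-dimethoxydibenzofuran F3. Aromatic Claisen rearrangement (N,N-diethylaniline, 190 °C) can end only at D6 and should give 1-allyl-7-ethoxy-3,9-dimethoxydibenzofuran-2-ol F4. Alkene isomerisation with RuHCl(CO)(PPh3)3 (cat.) should give 7-ethoxy-3,9-dimethoxy-1-[(E)-prop-1-enyl]dibenzofuran-2-ol F5. Lemieux–Johnson cleavage (OsO4 cat., NaIO4, 2,6-lutidine, aqueous dioxane) then gives 16.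

Step 13. The first displacement may be slow, since the bay phenoxide is flanked on both sides and the carbon it attacks sits between a formyl group and bromine. Forcing it with heat risks double arylation of 23 and fluoride-induced loss of the silylethyl group while ring B is still activated, which would open the way to Smiles scrambling. Fallback, setting out from 23 and 24 and returning at 26: reverse the order of assembly. 24 is added slowly to an excess of 23 (K2CO3, DMF, 0 °C) to give 5-bromo-4-(3,5-dimethoxyphenoxy)-6-fluorobenzene-1,3-dicarbaldehyde F6, which is purified. With only one activated fluorine left, F6 can be coupled with 19 under more forcing SNAr conditions without risk of double arylation, giving 26.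

Step 16. Copper-mediated closure may be slow at an aryl bromide flanked by two aryloxy groups on an electron-rich ring, so hydrodebromination or intermolecular coupling may compete; incomplete fluoride cleavage of the silylethyl ether is the second weak point. Fallback, setting out from 29 and returning at 31: separate the two events and change the bond-forming reaction. Bu4NF in THF at 60 °C frees phenol 30, which is isolated. A Buchwald–Hartwig etherification (Pd(OAc)2, tBuBrettPhos, K3PO4, toluene, 100 °C) then relies on oxidative addition at zerovalent palladium and C–O reductive elimination from a bulky phosphine complex, a path less sensitive to the electron-rich, hindered bromide. This fallback makes no compound outside the list (F0).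

## Further compounds

F1 | step 5 | [5-(benzyloxy)-6-methoxy-1-benzofuran-2-yl]acetic acid | OC(=O)Cc1cc2cc(OCc3ccccc3)c(OC)cc2o1
F2 | step 5 | [5-(benzyloxy)-6-methoxy-1-benzofuran-2-yl]acetyl chloride | ClC(=O)Cc1cc2cc(OCc3ccccc3)c(OC)cc2o1
F3 | step 8 | 2-(allyloxy)-7-ethoxy-3,9-dimethoxydibenzofuran | COc1cc2oc3cc(OCC)cc(OC)c3c2cc1OCC=C
F4 | step 8 | 1-allyl-7-ethoxy-3,9-dimethoxydibenzofuran-2-ol | COc1cc2oc3cc(OCC)cc(OC)c3c2c(CC=C)c1O
F5 | step 8 | 7-ethoxy-3,9-dimethoxy-1-[(E)-prop-1-enyl]dibenzofuran-2-ol | COc1cc2oc3cc(OCC)cc(OC)c3c2c(/C=C/C)c1O
F6 | step 13 | 5-bromo-4-(3,5-dimethoxyphenoxy)-6-fluorobenzene-1,3-dicarbaldehyde | COc1cc(OC)cc(Oc2c(C=O)cc(C=O)c(F)c2Br)c1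
F0 | step 16 | none | none
A1 | alternative 1 | 8-(benzyloxy)-3,7-dimethoxydibenzofuran-1,9-diol bridged across both oxygens by tetraisopropyldisiloxane-1,3-diyl | COc1cc2oc3cc(OC)cc4c3c2c(c1OCc1ccccc1)O[Si](C(C)C)(C(C)C)O[Si](C(C)C)(C(C)C)O4
A2 | alternative 1 | 12-membered macrocyclic diaryl ether (D4–O–F1) with the same disiloxane bridge between the F5 and D6 oxygens, D5–H and F6–H uncoupled | COc1cc2cc(c1OCc1ccccc1)O[Si](C(C)C)(C(C)C)O[Si](C(C)C)(C(C)C)Oc1cc(OC)cc(c1)O2
A3 | alternative 2 | pentamethyl ether of the target skeleton with formyl groups at B2 and B4 | COc1cc(OC)cc(Oc2c(C=O)cc(C=O)c3c2Oc2c(OC)cc4oc5cc(OC)cc(OC)c5c4c2O3)c1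
A4 | alternative 2 | 4,5,6-trifluorobenzene-1,3-dicarbaldehyde (4,5,6-trifluoroisophthalaldehyde) | O=Cc1cc(C=O)c(F)c(F)c1F
A5 | alternative 2 | 3,7,9-trimethoxy-2-[2-(trimethylsilyl)ethoxy]dibenzofuran-1-ol | COc1cc2oc3cc(OC)cc(OC)c3c2c(O)c1OCC[Si](C)(C)C
A6 | alternative 3 | 3-(benzyloxy)-2-(2-fluoro-4,6-dimethoxyphenyl)-5-methoxybenzene-1,4-diol | Oc1cc(OC)c(O)c(OCc2ccccc2)c1-c1c(F)cc(OC)cc1OC
A7 | alternative 3 | 3-(benzyloxy)-2-(2-fluoro-4,6-dimethoxyphenyl)-4-hydroxy-4-(1-methoxyethenyl)cyclobut-2-en-1-one (racemic) | C=C(OC)C1(O)C(OCc2ccccc2)=C(c2c(F)cc(OC)cc2OC)C1=O
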